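The route rests on cutting C2 of ring B (the pyran ring O1–C2–C3–C4–C4a–C8a), which carries both O1 and C1' of the fully substituted ring C, back to an aldehyde carbon. In a single operation the key step joins that carbon to the only unsubstituted carbon of 2,4-diformylphloroglucinol (C2–C1'), recloses ring B through O1–C2 and sets C2 trans to C3. Its precursor is the 3,4-cis 6-formyl lactol of rings A and B, carried as the 7-O-triisopropylsilyl ether so that the 5-hydroxyl is tied up in a hydrogen bond to the formyl group and only O1 can close.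

Key step: step 8

Assumption: the menthyl acetals of the two chroman enantiomers formed in step 5 are separable; lactol 10 is drawn closed on O1 as an anomeric mixture; (−)-menthol and the silyl chloride are treated as reagents.

Step 1
Reactants: 1 ethyl 3-methylbutanoate (ethyl isovalerate, two molecules)
Product: 2 ethyl 5-methyl-3-oxo-2-(propan-2-yl)hexanoate (racemic)
Conditions: NaH, THF, reflux; then aq. HCl
Reagents that add atoms: none
Why: Claisen self-condensation, driven by irreversible deprotonation of the β-keto ester; the racemic α-centre becomes sp2 in step 2.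

Step 2
Reactants: 2 ethyl 5-methyl-3-oxo-2-(propan-2-yl)hexanoate; 3 phloroglucinol (benzene-1,3,5-triol)
Product: 4 5,7-dihydroxy-4-(2-methylpropyl)-3-(propan-2-yl)-2H-chromen-2-one
Conditions: MeSO3H, 50 °C
Reagents that add atoms: none
Why: Pechmann condensation on the symmetric, highly nucleophilic triol (no regiochemical issue), with the ketone carbon becoming C4 (isobutyl) and the α-carbon becoming C3 (isopropyl).

Step 3
Reactants: 4 5,7-dihydroxy-4-(2-methylpropyl)-3-(propan-2-yl)-2H-chromen-2-one
Product: 5 5-hydroxy-4-(2-methylpropyl)-3-(propan-2-yl)-7-[tri(propan-2-yl)silyloxy]-2H-chromen-2-one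
Conditions: i-Pr3SiCl (1.05 equiv), imidazole, DMF, 0 °C
Reagents that add atoms: chlorotri(propan-2-yl)silane, CC(C)[Si](Cl)(C(C)C)C(C)C
Why: Selective silyl ether formation at the 7-hydroxyl, which is the more acidic one (para to C4a, conjugated with the lactone) and is not shielded by the C4 isobutyl group as the 5-hydroxyl is.

Step 4
Reactants: 5 5-hydroxy-4-(2-methylpropyl)-3-(propan-2-yl)-7-[tri(propan-2-yl)silyloxy]-2H-chromen-2-one
Product: 6 rac-(3R,4S)-5-hydroxy-4-(2-methylpropyl)-3-(propan-2-yl)-7-[tri(propan-2-yl)silyloxy]-3,4-dihydro-2H-chromen-2-one (3,4-cis)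
Conditions: H2 (40 bar), 10% Pd/C, EtOAc–AcOH, 50 °C
Reagents that add atoms: none
Why: Heterogeneous catalytic hydrogenation should add both hydrogens to the same face of the tetrasubstituted C3=C4 bond, so that isopropyl and isobutyl end up cis (racemic).

Step 5
Reactants: 6 rac-(3R,4S)-5-hydroxy-4-(2-methylpropyl)-3-(propan-2-yl)-7-[tri(propan-2-yl)silyloxy]-3,4-dihydro-2H-chromen-2-one
Product: 8 (2R,3R,4S)-2-[(1R,2S,5R)-menthyloxy]-4-(2-methylpropyl)-3-(propan-2-yl)-7-[tri(propan-2-yl)silyloxy]-3,4-dihydro-2H-chromen-5-ol (single diastereomer after separation), via racemic cis-lactol 7 (not isolated)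
Conditions: i-Bu2AlH (2.2 equiv), CH2Cl2, −78 °C; then (−)-menthol, pyridinium p-toluenesulfonate, 4 Å molecular sieves, CH2Cl2, rt; separation of diastereomers
Reagents that add atoms: (1R,2S,5R)-(−)-menthol, CC(C)[C@@H]1CC[C@@H](C)C[C@H]1O
Why: Half-reduction of the aryl lactone stops at the lactol aluminate at −78 °C, and Fischer-type acetalisation with (−)-menthol should give the equatorial 2,3-trans acetal of each chroman enantiomer; these are diastereomers and are separated (classical resolution), which fixes C3 as R and C4 as S and masks the aldehyde so that C3 cannot enolise.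

Step 6
Reactants: 8 (2R,3R,4S)-2-[(1R,2S,5R)-menthyloxy]-4-(2-methylpropyl)-3-(propan-2-yl)-7-[tri(propan-2-yl)silyloxy]-3,4-dihydro-2H-chromen-5-ol
Product: 10 (3R,4S)-2,5-dihydroxy-4-(2-methylpropyl)-3-(propan-2-yl)-7-[tri(propan-2-yl)silyloxy]-3,4-dihydro-2H-chromene-6-carbaldehyde (lactol, anomeric mixture), via formyl menthyl acetal 9 (not isolated)
Conditions: MgCl2, Et3N, (CH2O)n, MeCN, 70 °C; then 2 M aq. HCl, THF, rt
Reagents that add atoms: paraformaldehyde (as formaldehyde), C=O; water, O
Why: Magnesium phenoxide ortho-formylation (Casiraghi–Skattebøl type) can only reach C6, the one free position ortho to the single free phenol, while C3 is protected as the acetal; the acidic work-up then hydrolyses the acetal to the lactol, which stays closed on O1 because the 5-hydroxyl is chelated to the new formyl group.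

Step 7
Reactants: 3 phloroglucinol (benzene-1,3,5-triol)
Product: 11 2,4,6-trihydroxybenzene-1,3-dicarbaldehyde (2,4-diformylphloroglucinol)
Conditions: POCl3 (2.2 equiv), DMF, 1,4-dioxane, 0 °C to rt; then H2O
Reagents that add atoms: N,N-dimethylformamide, CN(C)C=O; water, O
Why: Double Vilsmeier–Haack formylation, held at the diformyl stage by stoichiometry because each formyl group deactivates the ring.

Step 8
Reactants: 10 (3R,4S)-2,5-dihydroxy-4-(2-methylpropyl)-3-(propan-2-yl)-7-[tri(propan-2-yl)silyloxy]-3,4-dihydro-2H-chromene-6-carbaldehyde; 11 2,4,6-trihydroxybenzene-1,3-dicarbaldehyde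
Product: 14 5-{(2R,3R,4S)-6-formyl-5-hydroxy-4-(2-methylpropyl)-3-(propan-2-yl)-7-[tri(propan-2-yl)silyloxy]-3,4-dihydro-2H-chromen-2-yl}-2,4,6-trihydroxybenzene-1,3-dicarbaldehyde, via hydroxy aldehyde 12 (not isolated), via quinone methide 13 (not isolated)
Conditions: NaOAc, AcOH, 50 °C
Reagents that add atoms: none
Why: In buffered acetic acid lactol 10 opens to hydroxy aldehyde 12, whose aldehyde carbon (C2) is attacked by the one free ring carbon of 11 and loses water to give the ring C ortho-quinone methide 13 with an exocyclic C1'=C2 bond; the ring A hydroxyl on C8a then adds to C2 and ring C rearomatises. The closest known reaction type is the Knoevenagel condensation of formylated phloroglucinols with aliphatic aldehydes to ortho-quinone methides that are trapped by oxygen nucleophiles (oxa-Michael addition). Ring B closes in a 6-exo-trig mode, since the attacked C2=C1' bond lies outside the new ring O1–C2–C3–C4–C4a–C8a. C2 is the only new stereocenter and is controlled by the ring: addition and its reverse equilibrate through 13, so the product should settle in the half-chair with the 2-aryl and 3-isopropyl groups equatorial and the 4-isobutyl group pseudoaxial, that is 2,3-trans (2R). Three selectivities are needed: closure on the C8a oxygen and not the C5 oxygen, which the 7-O-silyl group secures because closure on O5 would give up the only O–H···O=C chelate of the 6-formyl group; retention of C3, helped by the absence of amine catalysts (no enamine) and by an intramolecular trap that should outrun tautomerisation of 13 through C3; and condensation at the aliphatic aldehyde only, since the three aryl aldehydes are chelated and 11 has a single free carbon.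

Step 9
Reactants: 14 5-{(2R,3R,4S)-6-formyl-5-hydroxy-4-(2-methylpropyl)-3-(propan-2-yl)-7-[tri(propan-2-yl)silyloxy]-3,4-dihydro-2H-chromen-2-yl}-2,4,6-trihydroxybenzene-1,3-dicarbaldehyde
Product: 15 5-[(2R,3R,4S)-6-formyl-5,7-dihydroxy-4-(2-methylpropyl)-3-(propan-2-yl)-3,4-dihydro-2H-chromen-2-yl]-2,4,6-trihydroxybenzene-1,3-dicarbaldehyde (target CNP0328914.1)
Conditions: HF·pyridine, THF, 0 °C to rt
Reagents that add atoms: none
Why: Fluoride cleavage of the aryl silyl ether under acidic, non-basic conditions, so that no ring C phenoxide forms to reopen ring B and C2, C3, C4 and the closure regiochemistry stay untouched.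

Compound list
1 | ethyl 3-methylbutanoate (ethyl isovalerate) | CCOC(=O)CC(C)C | starting material
2 | ethyl 5-methyl-3-oxo-2-(propan-2-yl)hexanoate (racemic) | CCOC(=O)C(C(C)C)C(=O)CC(C)C | intermediate
3 | phloroglucinol (benzene-1,3,5-triol) | Oc1cc(O)cc(O)c1 | starting material
4 | 5,7-dihydroxy-4-(2-methylpropyl)-3-(propan-2-yl)-2H-chromen-2-one | CC(C)CC1=C(C(C)C)C(=O)Oc2cc(O)cc(O)c12 | intermediate
5 | 5-hydroxy-4-(2-methylpropyl)-3-(propan-2-yl)-7-[tri(propan-2-yl)silyloxy]-2H-chromen-2-one | CC(C)CC1=C(C(C)C)C(=O)Oc2cc(O[Si](C(C)C)(C(C)C)C(C)C)cc(O)c12 | intermediate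
6 | rac-(3R,4S)-5-hydroxy-4-(2-methylpropyl)-3-(propan-2-yl)-7-[tri(propan-2-yl)silyloxy]-3,4-dihydro-2H-chromen-2-one (racemate, 3,4-cis; the 3R,4S enantiomer is drawn) | CC(C)C[C@@H]1c2c(cc(O[Si](C(C)C)(C(C)C)C(C)C)cc2O)OC(=O)[C@@H]1C(C)C | intermediate
7 | rac-(3R,4S)-4-(2-methylpropyl)-3-(propan-2-yl)-7-[tri(propan-2-yl)silyloxy]-3,4-dihydro-2H-chromene-2,5-diol (racemic cis-lactol, anomeric mixture, not isolated) | CC(C)C[C@@H]1c2c(cc(O[Si](C(C)C)(C(C)C)C(C)C)cc2O)OC(O)[C@@H]1C(C)C | intermediate
8 | (2R,3R,4S)-2-[(1R,2S,5R)-menthyloxy]-4-(2-methylpropyl)-3-(propan-2-yl)-7-[tri(propan-2-yl)silyloxy]-3,4-dihydro-2H-chromen-5-ol | CC(C)C[C@@H]1c2c(cc(O[Si](C(C)C)(C(C)C)C(C)C)cc2O)O[C@@H](O[C@@H]3C[C@H](C)CC[C@H]3C(C)C)[C@@H]1C(C)C | intermediate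
9 | (2R,3R,4S)-5-hydroxy-2-[(1R,2S,5R)-menthyloxy]-4-(2-methylpropyl)-3-(propan-2-yl)-7-[tri(propan-2-yl)silyloxy]-3,4-dihydro-2H-chromene-6-carbaldehyde (not isolated) | CC(C)C[C@@H]1c2c(cc(O[Si](C(C)C)(C(C)C)C(C)C)c(C=O)c2O)O[C@@H](O[C@@H]3C[C@H](C)CC[C@H]3C(C)C)[C@@H]1C(C)C | intermediate
10 | (3R,4S)-2,5-dihydroxy-4-(2-methylpropyl)-3-(propan-2-yl)-7-[tri(propan-2-yl)silyloxy]-3,4-dihydro-2H-chromene-6-carbaldehyde (3,4-cis lactol, anomeric mixture; key-step precursor) | CC(C)C[C@@H]1c2c(cc(O[Si](C(C)C)(C(C)C)C(C)C)c(C=O)c2O)OC(O)[C@@H]1C(C)C | intermediate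
11 | 2,4,6-trihydroxybenzene-1,3-dicarbaldehyde (2,4-diformylphloroglucinol) | O=Cc1c(O)cc(O)c(C=O)c1O | intermediate
12 | (2R,3S)-3-{3-formyl-2,6-dihydroxy-4-[tri(propan-2-yl)silyloxy]phenyl}-5-methyl-2-(propan-2-yl)hexanal (open form of 10, not isolated) | CC(C)C[C@H](c1c(O)cc(O[Si](C(C)C)(C(C)C)C(C)C)c(C=O)c1O)[C@H](C=O)C(C)C | intermediate
13 | ring C ortho-quinone methide: 6-alkylidene-3,5-dihydroxy-2,4-diformylcyclohexa-2,4-dien-1-one with exocyclic C1'=C2, the alkylidene carrying the (2R,3S) side chain of 12 (not isolated) | CC(C)C[C@H](c1c(O)cc(O[Si](C(C)C)(C(C)C)C(C)C)c(C=O)c1O)[C@H](C=C1C(=O)C(C=O)=C(O)C(C=O)=C1O)C(C)C | intermediate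
14 | 5-{(2R,3R,4S)-6-formyl-5-hydroxy-4-(2-methylpropyl)-3-(propan-2-yl)-7-[tri(propan-2-yl)silyloxy]-3,4-dihydro-2H-chromen-2-yl}-2,4,6-trihydroxybenzene-1,3-dicarbaldehyde | CC(C)C[C@@H]1c2c(cc(O[Si](C(C)C)(C(C)C)C(C)C)c(C=O)c2O)O[C@@H](c2c(O)c(C=O)c(O)c(C=O)c2O)[C@@H]1C(C)C | intermediate
15 | 5-[(2R,3R,4S)-6-formyl-5,7-dihydroxy-4-(2-methylpropyl)-3-(propan-2-yl)-3,4-dihydro-2H-chromen-2-yl]-2,4,6-trihydroxybenzene-1,3-dicarbaldehyde (CNP0328914.1) | CC(C)C[C@@H]1c2c(cc(O)c(C=O)c2O)O[C@@H](c2c(O)c(C=O)c(O)c(C=O)c2O)[C@@H]1C(C)C | target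

Total step count: 9. Longest linear sequence: 8 steps (steps 1 to 6, 8 and 9); step 7 supplies the second fragment.

Steps most likely to fail

Step 8 (key step). The hindered aldehyde is mostly tied up as the lactol and the nucleophile carries two formyl groups, so condensation may be slow. During that time C3 could enolise, quinone methide 13 could tautomerise through C3, or the silyl ether could be lost before ring B closes. The fallback separates C–C bond formation from ring closure. It sets out from 10 and 11, which would be condensed at room temperature with 4-methylbenzenesulfinic acid in aqueous formic acid, the known three-component route to 2-(1-sulfonylalkyl)phenols. This would give the benzylic sulfone F1, in which C3 is no longer next to a carbonyl group. Treatment of F1 with NaHCO3 in CH2Cl2–water at room temperature would expel sulfinate, regenerate 13 without acid or heat, and let it close to 14, where the route is rejoined.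

Step 4 (hydrogenation). The tetrasubstituted, electron-rich C3=C4 bond may be reduced incompletely, or double-bond migration on the metal may erode the cis selectivity. The fallback sets the cis relationship by kinetic protonation instead of by syn addition. It sets out from 5, which would be reduced by electron transfer (SmI2, HMPA, t-BuOH, THF) to a lactone mixture rich in the trans-lactone F2. The mixture would be converted with LiN(SiMe3)2 (2.2 equiv, THF, −78 °C) into the dilithium enolate F3. Protonation with AcOH at −78 °C should occur on the face opposite the pseudoaxial C4 isobutyl group and return the cis-lactone 6.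

Step 5 (reduction, acetalisation and resolution). The lactone may be over-reduced, or the menthyl acetals of the two chroman enantiomers (and their anomers) may not separate. The fallback resolves one stage earlier. It sets out from 6, which would be opened with 1-phenylethylamine (the enantiomer required for F4 to crystallise) in toluene to diastereomeric hydroxy amides. The (2R,3S)-amide F4 would be isolated by crystallisation and relactonised (p-TsOH, toluene, reflux) to the enantiopure (3R,4S)-lactone F5. Reduction and acetalisation of F5 as in step 5 would then give 8 as a single diastereomer without separation.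

Further compounds
F1 | step 8 | 5-{(2R,3S)-3-{3-formyl-2,6-dihydroxy-4-[tri(propan-2-yl)silyloxy]phenyl}-5-methyl-1-(4-methylbenzenesulfonyl)-2-(propan-2-yl)hexyl}-2,4,6-trihydroxybenzene-1,3-dicarbaldehyde (epimers at the sulfonyl carbon) | CC(C)C[C@H](c1c(O)cc(O[Si](C(C)C)(C(C)C)C(C)C)c(C=O)c1O)[C@H](C(c1c(O)c(C=O)c(O)c(C=O)c1O)S(=O)(=O)c1ccc(C)cc1)C(C)C
F2 | step 4 | rac-(3S,4S)-5-hydroxy-4-(2-methylpropyl)-3-(propan-2-yl)-7-[tri(propan-2-yl)silyloxy]-3,4-dihydro-2H-chromen-2-one (trans-lactone) | CC(C)C[C@@H]1c2c(cc(O[Si](C(C)C)(C(C)C)C(C)C)cc2O)OC(=O)[C@H]1C(C)C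
F3 | step 4 | dilithium enolate-phenoxide of lactone 6 (racemic) | CC(C)C[C@@H]1c2c(cc(O[Si](C(C)C)(C(C)C)C(C)C)cc2[O-])OC([O-])=C1C(C)C.[Li+].[Li+]
F4 | step 5 | (2R,3S)-3-{2,6-dihydroxy-4-[tri(propan-2-yl)silyloxy]phenyl}-5-methyl-N-(1-phenylethyl)-2-(propan-2-yl)hexanamide (single diastereomer; the 1-phenylethyl group is drawn without its configuration) | CC(C)C[C@H](c1c(O)cc(O[Si](C(C)C)(C(C)C)C(C)C)cc1O)[C@H](C(=O)NC(C)c1ccccc1)C(C)C
F5 | step 5 | (3R,4S)-5-hydroxy-4-(2-methylpropyl)-3-(propan-2-yl)-7-[tri(propan-2-yl)silyloxy]-3,4-dihydro-2H-chromen-2-one (single enantiomer of 6) | CC(C)C[C@@H]1c2c(cc(O[Si](C(C)C)(C(C)C)C(C)C)cc2O)OC(=O)[C@@H]1C(C)C
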